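**Retrosynthetic overview**

1. Numbering: ring C1 (CH2OAc carbon C1'), C2 (CHO carbon C2'), C3, C4, C5=C6(CH3), C7, C8 (OH), C9 (side-chain methine C10). The strategy rests on the 1,4-relation of the C8 oxygen and the carbonyl-level carbon C2 through C9 and C1: O–C8–C9–C1–C2 is a γ-butyrolactone ring with C1' as its exocyclic methylene.
2. Target ⇐ C2 enol triflate (carbonylative formylation brings in C2') ⇐ nine-membered ketone ⇐ ring closure at C3–C4 by alkylation of a β-keto sulfone with a C4 allylic bromide; C3 and its activating sulfonyl group come from PhSO2CH2Li, which opens the lactone at C2.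
3. All-trans lactone ⇐ PMB alcohol addition at C1' and inversion at C8 ⇐ cis-α-methylene lactone ⇐ union of aldehyde 11 and bromide 7 at C8–C9 by chromium 2-(ethoxycarbonyl)allylation–lactonisation.
4. 7 ⇐ (S)-citronellal (one-carbon degradation, vinylalumination with ethyl propiolate, SN2' bromination); 11 ⇐ (E)-3-methylpent-2-en-4-yn-1-ol (silylation, alkyne hydroboration–oxidation).
5. Ring order: lactone first (step 6), carbocycle second (step 14), after the lactone has been opened (step 10). C3 is left out of the aldehyde because closing C2–C3 on the intact lactone would hold the E C5=C6 olefin in a bridged eight-membered ring.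

Key step: step 6

Assumption: the acyclic 2-(ethoxycarbonyl)allylchromium reagent reacts through the chair in which C10 is cis to the CH2Cr terminus (no A(1,2) strain with the ester), so the addition is taken to be syn, the lactone of step 6 is cis, and C8 is inverted in step 9.

**Route**

Step 1
Reactants: 1 (S)-citronellal
Product: 3 (2S)-2,6-dimethylhept-5-enal, via enamine 2 (not isolated)
Conditions: morpholine (1.0 equiv), K2CO3, toluene, 0 °C to rt, filter, concentrate; then CuCl (10 mol %), O2 (1 atm), MeCN, 0 °C to rt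
Reagents that add atoms: dioxygen, O=O
Why: Copper-catalysed aerobic cleavage of the electron-rich enamine C=C (one-carbon degradation of an aldehyde through its enamine) removes C1 as the formamide and leaves the trisubstituted olefin alone; the stereocentre is not touched and stays S, and exactly one equivalent of amine is used so that the α-branched product is not degraded or epimerised through a second enamine.

Step 2
Reactants: 3 (2S)-2,6-dimethylhept-5-enal; 4 ethyl propiolate
Product: 6 ethyl (4S)-3-hydroxy-4,8-dimethyl-2-methylidenenon-7-enoate (both C3 epimers), via vinylalane 5 (not isolated)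
Conditions: i-Bu2AlH, N-methylmorpholine N-oxide, THF, 0 °C; 4, 0 °C; then 3, 0 °C to rt; aqueous potassium sodium tartrate
Reagents that add atoms: none
Why: Hydroalumination of the propiolate gives the α-aluminoacrylate, which adds to the aldehyde (vinylalumination, the non-basic counterpart of the Baylis–Hillman reaction) quickly enough at 0 °C that the α-stereocentre of 3 is not epimerised; the new carbinol centre forms as a mixture, which does not matter because it is lost in step 3.

Step 3
Reactants: 6 ethyl (4S)-3-hydroxy-4,8-dimethyl-2-methylidenenon-7-enoate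
Product: 7 ethyl (2Z,4S)-2-(bromomethyl)-4,8-dimethylnona-2,7-dienoate
Conditions: NBS, Me2S, CH2Cl2, 0 °C to rt
Reagents that add atoms: N-bromosuccinimide, O=C1CCC(=O)N1Br
Why: The alkoxysulfonium salt of the allylic alcohol is displaced by bromide in the SN2' sense (Corey–Kim-type bromination of a Baylis–Hillman alcohol), which gives the conjugated Z bromide and leaves the remote olefin and the stereocentre untouched.

Step 4
Reactants: 8 (E)-3-methylpent-2-en-4-yn-1-ol
Product: 9 tert-butyldimethyl{[(2E)-3-methylpent-2-en-4-yn-1-yl]oxy}silane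
Conditions: TBSCl, imidazole, CH2Cl2, 0 °C to rt
Reagents that add atoms: tert-butyldimethylsilyl chloride, CC(C)(C)[Si](C)(C)Cl
Why: Routine silylation of a primary allylic alcohol protects the future C4 oxygen; the E olefin that becomes C5=C6 is already present in the starting material.

Step 5
Reactants: 9 tert-butyldimethyl{[(2E)-3-methylpent-2-en-4-yn-1-yl]oxy}silane
Product: 11 (3E)-5-[(tert-butyldimethylsilyl)oxy]-3-methylpent-3-enal, via dienylborane 10 (not isolated)
Conditions: (c-C6H11)2BH (from BH3·SMe2 and cyclohexene), THF, 0 °C; then 30% H2O2, NaH2PO4/Na2HPO4 buffer (pH 7), 0 °C; used crude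
Reagents that add atoms: hydrogen peroxide, OO
Why: The dialkylborane adds to the terminal alkyne faster than to the trisubstituted olefin and places boron on the terminal carbon (anti-Markovnikov hydroboration of an enyne), and buffered oxidation gives the enol, which is protonated at the α-carbon to the β,γ-unsaturated aldehyde without touching the E olefin.

Step 6
Reactants: 7 ethyl (2Z,4S)-2-(bromomethyl)-4,8-dimethylnona-2,7-dienoate; 11 (3E)-5-[(tert-butyldimethylsilyl)oxy]-3-methylpent-3-enal
Product: 15 (4R,5R)-cis-3-methylidene lactone (C8 epimeric to the target), via allylchromium reagent 12 (not isolated), via silyl ether 13 (not isolated), via hydroxy ester 14 (not isolated)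
Conditions: CrCl2 (10 mol %), 3,6-diphenyl-1,8-bis(4-isopropyl-4,5-dihydrooxazol-2-yl)carbazole (12 mol %, the enantiomer that directs attack to the Si face of the aldehyde), i-Pr2NEt, Mn powder, Me3SiCl, THF, rt; then aqueous citric acid, THF, 0 °C; pyridinium p-toluenesulfonate (cat.), toluene, 40 °C
Reagents that add atoms: none
Why: Divalent chromium reduces the allylic bromide to the ligand-bound allylchromium reagent 12 (trivalent chromium), whose olefin geometry equilibrates so that the geometry of 7 does not matter, while manganese returns the chromium and Me3SiCl releases the adduct as silyl ether 13 (Nozaki–Hiyama 2-(alkoxycarbonyl)allylation in its catalytic asymmetric form, a known reaction type). The reagent adds through its γ-carbon C9 to C8 in a closed chair transition state with the C7 chain equatorial and C10 cis to the CH2Cr terminus, the only arrangement free of A(1,2) strain between C10 and the ester, so C10 is axial and the adduct is syn. After desilylation the C8 hydroxyl of 14 attacks the ester carbon C2 (5-exo-trig acyl substitution with loss of ethanol) and closes the γ-butyrolactone O–C8–C9–C1–C2 as the cis isomer. C8 (R) is set by the ligand, which blocks the Re face of the aldehyde, and C9 (R) follows from C8 through the chair, so the ligand and not the weak methyl/methylene bias of C10 decides the C9–C10 relationship. The step needs chemoselectivity for the aldehyde and a base-free medium: the allylchromium reagent ignores esters, silyl ethers and isolated olefins, and the neutral conditions leave the β,γ-unsaturated aldehyde unconjugated and the E C5=C6 olefin in place. C8 is formed here with the configuration opposite to the target on purpose and is inverted in step 9.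

Step 7
Reactants: 15 (4R,5R)-cis-3-methylidene lactone
Product: 16 (3S,4R,5R)-3-{[(4-methoxybenzyl)oxy]methyl} lactone
Conditions: 4-methoxybenzyl alcohol (5 equiv), KOt-Bu (10 mol %), THF, 0 °C to rt
Reagents that add atoms: 4-methoxybenzyl alcohol, COc1ccc(CO)cc1
Why: Alkoxide-catalysed oxa-Michael addition to the α-methylene lactone places the oxygen on C1', and because addition and enolate protonation are reversible C1 equilibrates to the isomer with CH2OPMB trans to the branched C10 substituent on C9 (thermodynamic control).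

Step 8
Reactants: 16 (3S,4R,5R)-3-{[(4-methoxybenzyl)oxy]methyl} lactone
Product: 17 (2S,3R,4R)-4-hydroxy N,N-dimethylamide
Conditions: Me2NH·HCl, AlMe3, CH2Cl2, 0 °C to rt; aqueous potassium sodium tartrate
Reagents that add atoms: dimethylamine hydrochloride, CNC.Cl
Why: Aluminium amide aminolysis of the lactone opens the ring at C2 without touching the silyl or PMB ether and frees the C8 hydroxyl that has to be inverted; no stereocentre is affected.

Step 9
Reactants: 17 (2S,3R,4R)-4-hydroxy N,N-dimethylamide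
Product: 20 (3S,4R,5S)-all-trans lactone, via mesylate 18 (not isolated), via iminium lactone 19 (not isolated)
Conditions: Ms2O, Et3N, CH2Cl2, −20 °C to rt; then THF, aqueous NaH2PO4 (pH 5), rt
Reagents that add atoms: water, O
Why: The amide oxygen displaces the C8 mesylate from the rear (neighbouring-group participation, 5-exo-tet, inversion at C8) and the iminium ether is hydrolysed at slightly acidic pH with loss of dimethylamine (lactone inversion through a hydroxy amide), which gives the all-trans lactone with C8 (S) as in the target.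

Step 10
Reactants: 20 (3S,4R,5S)-all-trans lactone; 21 methyl phenyl sulfone
Product: 22 (3S,4R,5S)-5-hydroxy β-keto sulfone
Conditions: 21 (2.3 equiv), n-BuLi (2.2 equiv), THF, −78 °C; then 20, −78 to −40 °C; aqueous NH4Cl
Reagents that add atoms: none
Why: The sulfonyl carbanion adds to the lactone carbonyl C2 and the ring opens to the β-keto sulfone (Claisen-type acylation of a lithiated sulfone), which is deprotonated at once by the second equivalent and so is protected from a second addition and from enolisation towards C1; the carbanion carbon becomes C3 and carries the activating sulfonyl group.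

Step 11
Reactants: 22 (3S,4R,5S)-5-hydroxy β-keto sulfone
Product: 23 (3S,4R,5S)-5,9-bis(silyl ether) β-keto sulfone
Conditions: TBSOTf, 2,6-lutidine, CH2Cl2, −78 to 0 °C; aqueous citric acid work-up
Reagents that add atoms: tert-butyldimethylsilyl trifluoromethanesulfonate, CC(C)(C)[Si](C)(C)OS(=O)(=O)C(F)(F)F
Why: Silyl triflate silylation of the hindered secondary C8 hydroxyl draws the open-chain hydroxy ketone out of its equilibrium with the five-membered hemiketal, and any silyl enol ether of the keto sulfone is hydrolysed in the work-up.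

Step 12
Reactants: 23 (3S,4R,5S)-5,9-bis(silyl ether) β-keto sulfone
Product: 24 (3S,4R,5S)-9-hydroxy-5-silyloxy β-keto sulfone
Conditions: pyridinium p-toluenesulfonate (0.2 equiv), MeOH, rt
Reagents that add atoms: none
Why: Acid-catalysed methanolysis removes the unhindered primary allylic silyl ether at C4 much faster than the secondary one at C8, which is flanked by the branched C9 (selective desilylation).

Step 13
Reactants: 24 (3S,4R,5S)-9-hydroxy-5-silyloxy β-keto sulfone
Product: 25 (3S,4R,5S)-9-bromo-5-silyloxy β-keto sulfone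
Conditions: CBr4, PPh3, CH2Cl2, 0 °C
Reagents that add atoms: carbon tetrabromide, BrC(Br)(Br)Br
Why: Appel bromination of the primary allylic alcohol runs under neutral conditions with retention of the E olefin and makes C4 the electrophile for the ring closure.

Step 14
Reactants: 25 (3S,4R,5S)-9-bromo-5-silyloxy β-keto sulfone
Product: 26 (4E,7S,8R,9S)-2-(phenylsulfonyl)cyclonon-4-en-1-one (C2 epimers of the cyclononenone numbering)
Conditions: Cs2CO3, MeCN, 50 °C, slow addition of 25 to a final 0.002 M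
Reagents that add atoms: none
Why: The soft caesium enolate of the β-keto sulfone C-alkylates the primary allylic bromide in the SN2 sense and closes the nine-membered ring at C3–C4 (intramolecular alkylation of a β-keto sulfone, an established medium-ring closure) with the E geometry of C5=C6 carried over from 25; C3 forms as a mixture that is removed in step 15, and because only the C3–H is acidic enough for carbonate, C1 neither epimerises nor loses the PMB alkoxide.

Step 15
Reactants: 26 (4E,7S,8R,9S)-2-(phenylsulfonyl)cyclonon-4-en-1-one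
Product: 27 (4E,7S,8R,9S)-cyclonon-4-en-1-one
Conditions: SmI2 (2.5 equiv), THF–MeOH, −78 °C
Reagents that add atoms: none
Why: Single-electron reduction of the β-keto sulfone expels benzenesulfinate and the samarium enolate is protonated at C3 by methanol (reductive desulfonylation), which leaves the ketone, the ethers and C1 untouched.

Step 16
Reactants: 27 (4E,7S,8R,9S)-cyclonon-4-en-1-one
Product: 29 (1E,4E,7S,8R,9S)-cyclonona-1,4-dien-1-yl triflate, via potassium enolate 28 (not isolated)
Conditions: KN(SiMe3)2, THF, −78 °C; then PhNTf2, −78 to 0 °C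
Reagents that add atoms: N-phenylbis(trifluoromethanesulfonimide), O=S(=O)(N(c1ccccc1)S(=O)(=O)C(F)(F)F)C(F)(F)F
Why: The bulky amide removes a proton from the C3 methylene and not from the hindered C1 methine (kinetic enolate formation), the ring beside the E C5=C6 olefin allows only the C2=C3 geometry with C1 and C4 cis, and O-triflation fixes this enolate as the enol triflate.

Step 17
Reactants: 29 (1E,4E,7S,8R,9S)-cyclonona-1,4-dien-1-yl triflate
Product: 30 (1E,4E,7S,8R,9S)-9-(hydroxymethyl)cyclonona-1,4-dien-1-yl triflate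
Conditions: DDQ, CH2Cl2–NaH2PO4/Na2HPO4 buffer (pH 7), 0 °C
Reagents that add atoms: none
Why: DDQ abstracts hydride from the electron-rich PMB ether (oxidative PMB cleavage) and frees the C1' hydroxyl, while the enol triflate, the silyl ether and the unactivated olefins are not oxidised.

Step 18
Reactants: 30 (1E,4E,7S,8R,9S)-9-(hydroxymethyl)cyclonona-1,4-dien-1-yl triflate
Product: 31 [(1S,2E,5E,8S,9R)-2-(triflyloxy)cyclonona-2,5-dien-1-yl]methyl acetate
Conditions: Ac2O, pyridine, DMAP (cat.), CH2Cl2, 0 °C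
Reagents that add atoms: acetic anhydride, CC(=O)OC(C)=O
Why: DMAP-catalysed acylation of the only free hydroxyl installs the acetate before the base-sensitive enal exists.

Step 19
Reactants: 31 [(1S,2E,5E,8S,9R)-2-(triflyloxy)cyclonona-2,5-dien-1-yl]methyl acetate
Product: 32 [(1R,2E,5E,8S,9R)-2-formyl-8-silyloxycyclonona-2,5-dien-1-yl]methyl acetate
Conditions: Pd(PPh3)4 (5 mol %), CO (1 atm), Bu3SnH (slow addition), LiCl, THF, 50 °C
Reagents that add atoms: carbon monoxide, [C-]#[O+]
Why: Oxidative addition of zerovalent palladium to the enol triflate, CO insertion and hydride transfer from the tin hydride to the acylpalladium species (Stille-type carbonylative formylation) give the enal with the C2=C3 geometry of the triflate retained, and the neutral conditions do not conjugate the skipped diene.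

Step 20
Reactants: 32 [(1R,2E,5E,8S,9R)-2-formyl-8-silyloxycyclonona-2,5-dien-1-yl]methyl acetate
Product: 33 hydroxyacetyldictyolal
Conditions: HF·pyridine, pyridine, THF, 0 °C to rt
Reagents that add atoms: none
Why: Buffered fluoride cleaves the secondary silyl ether (desilylation) without acyl migration, conjugation of the skipped diene or attack on the enal, and gives the target.

**Compound list**

1 | (S)-citronellal, (3S)-3,7-dimethyloct-6-enal | O=CC[C@@H](C)CCC=C(C)C | starting material
2 | 4-[(1E,3S)-3,7-dimethylocta-1,6-dien-1-yl]morpholine | C1COCCN1/C=C/[C@@H](C)CCC=C(C)C | intermediate (not isolated)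
3 | (2S)-2,6-dimethylhept-5-enal | O=C[C@@H](C)CCC=C(C)C | intermediate
4 | ethyl propiolate | C#CC(=O)OCC | starting material
5 | ethyl 2-(diisobutylalumanyl)prop-2-enoate | C=C(C(=O)OCC)[Al](CC(C)C)CC(C)C | intermediate (not isolated)
6 | ethyl (4S)-3-hydroxy-4,8-dimethyl-2-methylidenenon-7-enoate (C3 epimers) | C=C(C(=O)OCC)C(O)[C@@H](C)CCC=C(C)C | intermediate
7 | ethyl (2Z,4S)-2-(bromomethyl)-4,8-dimethylnona-2,7-dienoate | CCOC(=O)/C(CBr)=C/[C@@H](C)CCC=C(C)C | intermediate
8 | (E)-3-methylpent-2-en-4-yn-1-ol | C#C/C(C)=C/CO | starting material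
9 | tert-butyldimethyl{[(2E)-3-methylpent-2-en-4-yn-1-yl]oxy}silane | C#C/C(C)=C/CO[Si](C)(C)C(C)(C)C | intermediate
10 | tert-butyl{[(2E,4E)-5-(dicyclohexylboranyl)-3-methylpenta-2,4-dien-1-yl]oxy}dimethylsilane | CC(C)(C)[Si](C)(C)OC/C=C(C)/C=C/B(C1CCCCC1)C1CCCCC1 | intermediate (not isolated)
11 | (3E)-5-[(tert-butyldimethylsilyl)oxy]-3-methylpent-3-enal | O=CC/C(C)=C/CO[Si](C)(C)C(C)(C)C | intermediate
12 | ethyl (4S)-2-[(dichlorochromio)methyl]-4,8-dimethylnona-2,7-dienoate (trivalent chromium, chiral ligand not drawn, olefin geometry mobile) | CCOC(=O)C(C[Cr](Cl)Cl)=C[C@@H](C)CCC=C(C)C | intermediate (not isolated)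
13 | ethyl (3R,4R,6E)-8-[(tert-butyldimethylsilyl)oxy]-6-methyl-3-[(2S)-6-methylhept-5-en-2-yl]-2-methylidene-4-[(trimethylsilyl)oxy]oct-6-enoate | C=C(C(=O)OCC)[C@@H]([C@@H](C)CCC=C(C)C)[C@H](O[Si](C)(C)C)C/C(C)=C/CO[Si](C)(C)C(C)(C)C | intermediate (not isolated)
14 | ethyl (3R,4R,6E)-8-[(tert-butyldimethylsilyl)oxy]-4-hydroxy-6-methyl-3-[(2S)-6-methylhept-5-en-2-yl]-2-methylideneoct-6-enoate | C=C(C(=O)OCC)[C@@H]([C@@H](C)CCC=C(C)C)[C@H](O)C/C(C)=C/CO[Si](C)(C)C(C)(C)C | intermediate (not isolated)
15 | (4R,5R)-5-{(2E)-4-[(tert-butyldimethylsilyl)oxy]-2-methylbut-2-en-1-yl}-3-methylidene-4-[(2S)-6-methylhept-5-en-2-yl]oxolan-2-one (cis) | C=C1C(=O)O[C@H](C/C(C)=C/CO[Si](C)(C)C(C)(C)C)[C@@H]1[C@@H](C)CCC=C(C)C | intermediate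
16 | (3S,4R,5R)-5-{(2E)-4-[(tert-butyldimethylsilyl)oxy]-2-methylbut-2-en-1-yl}-3-{[(4-methoxybenzyl)oxy]methyl}-4-[(2S)-6-methylhept-5-en-2-yl]oxolan-2-one | COc1ccc(COC[C@H]2C(=O)O[C@H](C/C(C)=C/CO[Si](C)(C)C(C)(C)C)[C@@H]2[C@@H](C)CCC=C(C)C)cc1 | intermediate
17 | (2S,3R,4R,6E)-8-[(tert-butyldimethylsilyl)oxy]-4-hydroxy-2-{[(4-methoxybenzyl)oxy]methyl}-N,N,6-trimethyl-3-[(2S)-6-methylhept-5-en-2-yl]oct-6-enamide | CN(C)C(=O)[C@H](COCc1ccc(OC)cc1)[C@@H]([C@@H](C)CCC=C(C)C)[C@H](O)C/C(C)=C/CO[Si](C)(C)C(C)(C)C | intermediate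
18 | (2S,3R,4R,6E)-8-[(tert-butyldimethylsilyl)oxy]-4-[(methanesulfonyl)oxy]-2-{[(4-methoxybenzyl)oxy]methyl}-N,N,6-trimethyl-3-[(2S)-6-methylhept-5-en-2-yl]oct-6-enamide | CN(C)C(=O)[C@H](COCc1ccc(OC)cc1)[C@@H]([C@@H](C)CCC=C(C)C)[C@H](OS(C)(=O)=O)C/C(C)=C/CO[Si](C)(C)C(C)(C)C | intermediate (not isolated)
19 | N-[(3S,4R,5S)-5-{(2E)-4-[(tert-butyldimethylsilyl)oxy]-2-methylbut-2-en-1-yl}-3-{[(4-methoxybenzyl)oxy]methyl}-4-[(2S)-6-methylhept-5-en-2-yl]oxolan-2-ylidene]-N-methylmethanaminium methanesulfonate | C[N+](C)=C1O[C@@H](C/C(C)=C/CO[Si](C)(C)C(C)(C)C)[C@H]([C@@H](C)CCC=C(C)C)[C@H]1COCc1ccc(OC)cc1.CS(=O)(=O)[O-] | intermediate (not isolated)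
20 | (3S,4R,5S)-5-{(2E)-4-[(tert-butyldimethylsilyl)oxy]-2-methylbut-2-en-1-yl}-3-{[(4-methoxybenzyl)oxy]methyl}-4-[(2S)-6-methylhept-5-en-2-yl]oxolan-2-one (all-trans) | COc1ccc(COC[C@H]2C(=O)O[C@@H](C/C(C)=C/CO[Si](C)(C)C(C)(C)C)[C@@H]2[C@@H](C)CCC=C(C)C)cc1 | intermediate
21 | methyl phenyl sulfone | CS(=O)(=O)c1ccccc1 | starting material
22 | (3S,4R,5S,7E)-9-[(tert-butyldimethylsilyl)oxy]-5-hydroxy-3-{[(4-methoxybenzyl)oxy]methyl}-7-methyl-4-[(2S)-6-methylhept-5-en-2-yl]-1-(phenylsulfonyl)non-7-en-2-one (in equilibrium with its five-membered hemiketal) | O=S(=O)(CC(=O)[C@H](COCc1ccc(OC)cc1)[C@@H]([C@@H](C)CCC=C(C)C)[C@@H](O)C/C(C)=C/CO[Si](C)(C)C(C)(C)C)c1ccccc1 | intermediate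
23 | (3S,4R,5S,7E)-5,9-bis[(tert-butyldimethylsilyl)oxy]-3-{[(4-methoxybenzyl)oxy]methyl}-7-methyl-4-[(2S)-6-methylhept-5-en-2-yl]-1-(phenylsulfonyl)non-7-en-2-one | O=S(=O)(CC(=O)[C@H](COCc1ccc(OC)cc1)[C@@H]([C@@H](C)CCC=C(C)C)[C@@H](O[Si](C)(C)C(C)(C)C)C/C(C)=C/CO[Si](C)(C)C(C)(C)C)c1ccccc1 | intermediate
24 | (3S,4R,5S,7E)-5-[(tert-butyldimethylsilyl)oxy]-9-hydroxy-3-{[(4-methoxybenzyl)oxy]methyl}-7-methyl-4-[(2S)-6-methylhept-5-en-2-yl]-1-(phenylsulfonyl)non-7-en-2-one | O=S(=O)(CC(=O)[C@H](COCc1ccc(OC)cc1)[C@@H]([C@@H](C)CCC=C(C)C)[C@@H](O[Si](C)(C)C(C)(C)C)C/C(C)=C/CO)c1ccccc1 | intermediate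
25 | (3S,4R,5S,7E)-9-bromo-5-[(tert-butyldimethylsilyl)oxy]-3-{[(4-methoxybenzyl)oxy]methyl}-7-methyl-4-[(2S)-6-methylhept-5-en-2-yl]-1-(phenylsulfonyl)non-7-en-2-one | O=S(=O)(CC(=O)[C@H](COCc1ccc(OC)cc1)[C@@H]([C@@H](C)CCC=C(C)C)[C@@H](O[Si](C)(C)C(C)(C)C)C/C(C)=C/CBr)c1ccccc1 | intermediate
26 | (4E,7S,8R,9S)-7-[(tert-butyldimethylsilyl)oxy]-9-{[(4-methoxybenzyl)oxy]methyl}-5-methyl-8-[(2S)-6-methylhept-5-en-2-yl]-2-(phenylsulfonyl)cyclonon-4-en-1-one (C2 epimers) | COc1ccc(COC[C@H]2C(=O)C(S(=O)(=O)c3ccccc3)C/C=C(\C)C[C@H](O[Si](C)(C)C(C)(C)C)[C@@H]2[C@@H](C)CCC=C(C)C)cc1 | intermediate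
27 | (4E,7S,8R,9S)-7-[(tert-butyldimethylsilyl)oxy]-9-{[(4-methoxybenzyl)oxy]methyl}-5-methyl-8-[(2S)-6-methylhept-5-en-2-yl]cyclonon-4-en-1-one | COc1ccc(COC[C@H]2C(=O)CC/C=C(\C)C[C@H](O[Si](C)(C)C(C)(C)C)[C@@H]2[C@@H](C)CCC=C(C)C)cc1 | intermediate
28 | potassium (1E,4E,7S,8R,9S)-7-[(tert-butyldimethylsilyl)oxy]-9-{[(4-methoxybenzyl)oxy]methyl}-5-methyl-8-[(2S)-6-methylhept-5-en-2-yl]cyclonona-1,4-dien-1-olate | [K+].COc1ccc(COC[C@H]2/C([O-])=C\C/C=C(\C)C[C@H](O[Si](C)(C)C(C)(C)C)[C@@H]2[C@@H](C)CCC=C(C)C)cc1 | intermediate (not isolated)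
29 | (1E,4E,7S,8R,9S)-7-[(tert-butyldimethylsilyl)oxy]-9-{[(4-methoxybenzyl)oxy]methyl}-5-methyl-8-[(2S)-6-methylhept-5-en-2-yl]cyclonona-1,4-dien-1-yl trifluoromethanesulfonate | COc1ccc(COC[C@H]2/C(OS(=O)(=O)C(F)(F)F)=C\C/C=C(\C)C[C@H](O[Si](C)(C)C(C)(C)C)[C@@H]2[C@@H](C)CCC=C(C)C)cc1 | intermediate
30 | (1E,4E,7S,8R,9S)-7-[(tert-butyldimethylsilyl)oxy]-9-(hydroxymethyl)-5-methyl-8-[(2S)-6-methylhept-5-en-2-yl]cyclonona-1,4-dien-1-yl trifluoromethanesulfonate | OC[C@H]1/C(OS(=O)(=O)C(F)(F)F)=C\C/C=C(\C)C[C@H](O[Si](C)(C)C(C)(C)C)[C@@H]1[C@@H](C)CCC=C(C)C | intermediate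
31 | [(1S,2E,5E,8S,9R)-8-[(tert-butyldimethylsilyl)oxy]-6-methyl-9-[(2S)-6-methylhept-5-en-2-yl]-2-{[(trifluoromethyl)sulfonyl]oxy}cyclonona-2,5-dien-1-yl]methyl acetate | CC(=O)OC[C@H]1/C(OS(=O)(=O)C(F)(F)F)=C\C/C=C(\C)C[C@H](O[Si](C)(C)C(C)(C)C)[C@@H]1[C@@H](C)CCC=C(C)C | intermediate
32 | [(1R,2E,5E,8S,9R)-8-[(tert-butyldimethylsilyl)oxy]-2-formyl-6-methyl-9-[(2S)-6-methylhept-5-en-2-yl]cyclonona-2,5-dien-1-yl]methyl acetate | CC(=O)OC[C@H]1/C(C=O)=C\C/C=C(\C)C[C@H](O[Si](C)(C)C(C)(C)C)[C@@H]1[C@@H](C)CCC=C(C)C | intermediate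
33 | hydroxyacetyldictyolal, [(1R,2E,5E,8S,9R)-2-formyl-8-hydroxy-6-methyl-9-[(2S)-6-methylhept-5-en-2-yl]cyclonona-2,5-dien-1-yl]methyl acetate | CC(=O)OC[C@H]1/C(C=O)=C\C/C=C(\C)C[C@H](O)[C@@H]1[C@@H](C)CCC=C(C)C | target

**Step count**

Total: 20 steps. Longest linear sequence: 18 steps (steps 1–3 and 6–20, from (S)-citronellal).

**Steps most likely to fail, and fallbacks**

Step 6. The risk is the sense of simple diastereoselection: if the bulky ligand sphere forces C10 into the equatorial position of the chair, the addition runs anti instead of syn. The fallback then changes the stereochemical plan, not only the ligand. It sets out again from 7 and 11 with the enantiomeric ligand, so that the Re face of the aldehyde is attacked; an anti addition then gives directly the trans lactone (4R,5S)-5-{(2E)-4-[(tert-butyldimethylsilyl)oxy]-2-methylbut-2-en-1-yl}-3-methylidene-4-[(2S)-6-methylhept-5-en-2-yl]oxolan-2-one F1, in which C8 already has the S configuration. PMB alcohol addition under the conditions of step 7 converts it into 20, where the route is rejoined; the inversion steps 8 and 9 fall away.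

Step 14. The risk is that closure of the nine-membered ring by C-alkylation is slower than intermolecular alkylation or O-alkylation of the keto sulfone enolate. The fallback sets out from alcohol 24, which is converted with methyl chloroformate and pyridine into (2E,5S,6R,7S)-5-[(tert-butyldimethylsilyl)oxy]-7-{[(4-methoxybenzyl)oxy]methyl}-3-methyl-6-[(2S)-6-methylhept-5-en-2-yl]-8-oxo-9-(phenylsulfonyl)non-2-en-1-yl methyl carbonate F2. With Pd(PPh3)4 and 1,2-bis(diphenylphosphino)ethane in THF at high dilution and 60 °C, zerovalent palladium ionises the carbonate to a π-allylpalladium complex with loss of CO2; the methoxide set free deprotonates the keto sulfone, and the stabilised carbanion attacks the less substituted allyl terminus C4 (Tsuji–Trost cyclisation under neutral conditions, which favours medium rings with stabilised carbanions). This gives 26, where the route is rejoined.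

Step 16. The risk is enolisation towards C1, which would be followed by β-elimination of the PMB alkoxide, or formation of the regioisomeric triflate. The fallback sets out from ketone 27, which is condensed with 2,4,6-triisopropylbenzenesulfonohydrazide to N'-[(4E,7S,8R,9R)-7-[(tert-butyldimethylsilyl)oxy]-9-{[(4-methoxybenzyl)oxy]methyl}-5-methyl-8-[(2S)-6-methylhept-5-en-2-yl]cyclonon-4-en-1-ylidene]-2,4,6-triisopropylbenzenesulfonohydrazide F3. Treatment with n-BuLi (2.2 equiv) in THF from −78 to 0 °C (Shapiro reaction, in which deprotonation at the less substituted α-carbon C3 is inherent) gives the C2 vinyllithium, which is quenched with DMF to (1E,4E,7S,8R,9R)-7-[(tert-butyldimethylsilyl)oxy]-9-{[(4-methoxybenzyl)oxy]methyl}-5-methyl-8-[(2S)-6-methylhept-5-en-2-yl]cyclonona-1,4-diene-1-carbaldehyde F4. DDQ then frees the alcohol to give (1E,4E,7S,8R,9R)-7-[(tert-butyldimethylsilyl)oxy]-9-(hydroxymethyl)-5-methyl-8-[(2S)-6-methylhept-5-en-2-yl]cyclonona-1,4-diene-1-carbaldehyde F5, and acetylation (Ac2O, pyridine) gives 32, where the route is rejoined; steps 17–19 are replaced.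

Further compounds
F1 | step 6 | (4R,5S)-5-{(2E)-4-[(tert-butyldimethylsilyl)oxy]-2-methylbut-2-en-1-yl}-3-methylidene-4-[(2S)-6-methylhept-5-en-2-yl]oxolan-2-one | C=C1C(=O)O[C@@H](C/C(C)=C/CO[Si](C)(C)C(C)(C)C)[C@@H]1[C@@H](C)CCC=C(C)C
F2 | step 14 | (2E,5S,6R,7S)-5-[(tert-butyldimethylsilyl)oxy]-7-{[(4-methoxybenzyl)oxy]methyl}-3-methyl-6-[(2S)-6-methylhept-5-en-2-yl]-8-oxo-9-(phenylsulfonyl)non-2-en-1-yl methyl carbonate | O=S(=O)(CC(=O)[C@H](COCc1ccc(OC)cc1)[C@@H]([C@@H](C)CCC=C(C)C)[C@@H](O[Si](C)(C)C(C)(C)C)C/C(C)=C/COC(=O)OC)c1ccccc1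
F3 | step 16 | N'-[(4E,7S,8R,9R)-7-[(tert-butyldimethylsilyl)oxy]-9-{[(4-methoxybenzyl)oxy]methyl}-5-methyl-8-[(2S)-6-methylhept-5-en-2-yl]cyclonon-4-en-1-ylidene]-2,4,6-triisopropylbenzenesulfonohydrazide | COc1ccc(COC[C@H]2C(=NNS(=O)(=O)c3c(C(C)C)cc(C(C)C)cc3C(C)C)CC/C=C(\C)C[C@H](O[Si](C)(C)C(C)(C)C)[C@@H]2[C@@H](C)CCC=C(C)C)cc1
F4 | step 16 | (1E,4E,7S,8R,9R)-7-[(tert-butyldimethylsilyl)oxy]-9-{[(4-methoxybenzyl)oxy]methyl}-5-methyl-8-[(2S)-6-methylhept-5-en-2-yl]cyclonona-1,4-diene-1-carbaldehyde | COc1ccc(COC[C@H]2/C(C=O)=C\C/C=C(\C)C[C@H](O[Si](C)(C)C(C)(C)C)[C@@H]2[C@@H](C)CCC=C(C)C)cc1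
F5 | step 16 | (1E,4E,7S,8R,9R)-7-[(tert-butyldimethylsilyl)oxy]-9-(hydroxymethyl)-5-methyl-8-[(2S)-6-methylhept-5-en-2-yl]cyclonona-1,4-diene-1-carbaldehyde | OC[C@H]1/C(C=O)=C\C/C=C(\C)C[C@H](O[Si](C)(C)C(C)(C)C)[C@@H]1[C@@H](C)CCC=C(C)C
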